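**Remark:** ring atoms are numbered C1 (secondary carbinol), C2=C3, C4, C5 (tertiary carbinol), C6, and chain atoms C1'–C16'; 5-phenylpent-1-yne and 1,11-dibromoundecane are taken as commercial.

## Analysis of the target

The target 23 is (1S,3S)-1-[(12Z)-16-phenylhexadec-12-en-1-yl]cyclohex-4-ene-1,3-diol. In the numbering used here it is a cyclohex-2-en-1-ol with C1 as CHOH, a C2=C3 double bond, C4H2, the tertiary carbinol C5 and C6H2. C5 carries a sixteen-carbon chain with a cis C12'=C13' alkene and a terminal phenyl ring. Both stereocentres, C1 and C5, are S, and the two hydroxyl groups, 1,3-related through C6, sit on the same ring face (cis-diol). The allylic C1–OH and the tertiary C5–OH ionise and dehydrate easily; two eliminations aromatise the ring, and at the enone oxidation level one elimination already leads to a phenol. The cis chain alkene excludes unselective hydrogenation, halonium chemistry and isomerising conditions late in the route. The hard point is C5: its three carbon substituents are all methylene groups (C4, C6, C1'), and C4 and C6 differ only in what lies one atom further out, so a face-selective addition to a C5 ketone cannot tell them apart. The strategy rests on reading C5 as a carbinol carbon whose two ring arms each end in a carbonyl-level carbon (C1 through C6, C3 through C4). Each arm is then the result of an acyl anion opening an oxirane, and the two arms can be told apart when one is an oxirane CH2 and the other a CH2–O sulfonate of a 2-substituted glycidol.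

## Retrosynthetic reasoning

**C1 carbinol and protecting group.** The target 23 is traced back to its C5 silyl ether 22, and the C1 carbinol to the carbonyl of enone 21. This leaves C5 as the only stereocentre and puts C1 at the ketone level, which is what an aldol ring closure delivers. The forward reduction must be 1,2-selective and must add hydrogen to the ring face opposite the silyloxy group.

**C2=C3 bond.** Enone 21 is the retron of an aldol condensation. Cutting C2=C3 gives keto aldehyde 19, with the cyclic aldol 20 in between. In 19 the ketone methyl (C2) and the aldehyde carbon (C3) are the only pair that can close a six-membered ring; every other enolisation mode would give a four-membered ring. The forward step must close the ring without expelling the β-silyloxy group.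

**Carbonyl masking.** Both carbonyls of 19 are masked as dithianes in 18, and the silyl group is removed to give tertiary alcohol 17. The silyl ether is put on before unmasking because a free tertiary β-hydroxy ketone would be open to retro-aldol cleavage.

**C3–C4 bond.** The 1,3 relationship between the C5 oxygen and C3 is that of an acyl anion adding to an oxirane. Cutting C3–C4 gives oxirane 14 and 1,3-dithiane 15, used as its anion 16. The forward step is an SN2 opening at the oxirane CH2 that leaves the C5–O bond alone.

**C1–C6 bond (key disconnection).** The same retron is applied on the other arm, with the added demand that the oxirane of 14 be created in the same operation. Cutting C1–C6 leads to epoxy tosylate 10 and 2-methyl-1,3-dithiane 11, used as its anion 12. Opening of the original oxirane frees the C5 alkoxide 13, which closes the new oxirane on the former sulfonate arm. One C–C bond is gained, the electrophile for the next C–C bond is regenerated, and the C5–O bond is never broken. The forward step must attack the oxirane CH2 and not the sulfonate CH2.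

**C5 stereocentre.** Tosylate 10 comes from epoxy alcohol 9, and 9 from asymmetric epoxidation of the 2-substituted allyl alcohol 8. Here C5 becomes a stereocentre under reagent control, at a stage where its two future ring arms are as different as they can be: one is an alkene CH2, the other carries the hydroxyl.

**C5–C1' bond.** Allyl alcohol 8 is cut between C5 and C1' into propargyl alcohol 6 and the chain Grignard reagent 7. A carbomagnesiation brings in the complete chain in one step and creates the 1,1-disubstituted alkene.

**Chain.** Reagent 7 comes from bromide 5, whose cis alkene comes from alkyne 4 by semi-hydrogenation. Alkyne 4 is cut at the propargylic C–C bond into 5-phenylpent-1-yne 1 (as acetylide 3) and 1,11-dibromoundecane 2.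

## Alternatives that were turned down

**Alternative 1:** The C1–O bond is traced to a C1=C2 alkene and the oxygen already on C5; the C2=C3 alkene then comes from loss of HI, and the ring is taken ready-made from a Birch reduction.
- **Forward key step.** The tert-butyl carbonate A2 would be treated with IBr at low temperature. The iodonium ion on C1=C2 is captured across the ring by the carbonate carbonyl oxygen, the tert-butyl group is lost and the bridged iodocarbonate A1 forms. Elimination of HI toward C3, carbonate methanolysis and semi-hydrogenation of the chain alkyne would finish the synthesis. The chain must stay an alkyne until then, because IBr would also attack a cis alkene. A2 would come from 1,2-addition of the C16 alkynyl chain to cyclohex-3-en-1-one A3 and Boc protection.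
- **For.** The bicyclic carbonate can only form with the two oxygens cis, so the relative configuration is guaranteed by the tether. On this point it is stronger than the chosen route, which leaves the C1 configuration to a hydride reduction. It is also shorter, at about eight operations.
- **Against.** In A3 the two α-methylene arms differ only by a remote double bond, so no dependable enantioselective addition exists; A2 would be racemic and need a resolution. A3 also enolises and conjugates readily. The transannular closure needs an axial carbonate in a boat-like arrangement and competes with capture of the iodonium ion by bromide.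
- **Comparison.** The chosen route gives up the tether-guaranteed cis relationship but sets C5 absolutely, by a catalytic reagent-controlled step, before anything else is built.

**Alternative 2:** The C4–C5 bond and the C2=C3 alkene are traced to a [3,3] rearrangement, with the chain cut back to its first carbon, C1'.
- **Forward key step.** The lactone A5 would be enolised and O-silylated to the silyl ketene acetal A6. On warming, A6 rearranges through the boat transition state that the ring enforces, opens the lactone and closes the cyclohexene, giving acid A4 after hydrolysis of the silyl ester.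
- **For.** One pericyclic step makes the ring, the fully substituted C5 and the correctly placed alkene, with no elimination needed. The rigid boat relays the configuration of the C1 carbinol to C5. On this relay of C1 to C5 it is stronger than the chosen route.
- **Against.** A4 carries only the carboxyl carbon C1' on C5. The other fifteen chain carbons, including the cis alkene, would have to be attached at a neopentyl position, and C1' reduced to a methylene group in the presence of the ring alkene. Olefination followed by saturation of a new C1'=C2' bond cannot be made selective against two other alkenes, and deoxygenative routes cost four or five more steps. A5 itself needs two adjacent oxygenated stereocentres and its own multi-step preparation.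
- **Comparison.** The chosen route brings the whole chain in at step 3 and needs about half the number of operations.

**Alternative 3:** The C1–C2 and C3–C4 bonds are cut at once, as a two-carbon insertion of ethyne into a four-membered ketone.
- **Forward key step.** The prochiral cyclobutanone A8 would be treated with Ni(cod)2, a chiral phosphine and ethyne. Oxidative coupling of carbonyl and alkyne at zerovalent nickel, β-carbon elimination of one of the two enantiotopic ring bonds and reductive elimination would give enone A7, which is the same compound as 21 of the chosen route; the endgame would be identical.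
- **For.** It is the shortest route on paper, since the ring enlargement and the creation of the C5 stereocentre are one catalytic event. On step count it is stronger than the chosen route.
- **Against.** Such insertions are established for internal alkynes; ethyne is prone to oligomerisation at zerovalent nickel. The catalyst would have to tell apart two ring bonds whose only difference is a silyloxy group against a long alkyl group on the remote carbon, and the β-oxygen substituent and the chain alkene are further points of attack for low-valent nickel.
- **Comparison.** The chosen route is longer to 21 but uses only reaction types with close analogy, and its source of chirality is a well-understood epoxidation.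

Key step: step 6

## Route

**Step 1**
Reactants: 1 5-phenylpent-1-yne; 2 1,11-dibromoundecane
Product: 4 (16-bromohexadec-4-yn-1-yl)benzene, via lithium 5-phenylpent-1-yn-1-ide 3 (not isolated)
Conditions: 1, nBuLi, THF, −78 → 0 °C; then 2 (3 equiv), DMPU, 0 °C → rt
Reagents that add atoms: none
Why: Alkylation of a lithium acetylide with a primary bromide (SN2); the excess of the symmetrical dibromide limits double alkylation and the surplus is recovered.

**Step 2**
Reactants: 4 (16-bromohexadec-4-yn-1-yl)benzene
Product: 5 [(4Z)-16-bromohexadec-4-en-1-yl]benzene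
Conditions: H2 (1 atm), Pd/CaCO3 poisoned with Pb(OAc)2, quinoline, hexane/EtOAc, rt
Reagents that add atoms: none
Why: Lindlar-type semi-hydrogenation; syn delivery of hydrogen on the poisoned palladium surface should give the cis alkene, and the primary bromide and the arene should be untouched.

**Step 3**
Reactants: 5 [(4Z)-16-bromohexadec-4-en-1-yl]benzene; 6 prop-2-yn-1-ol
Product: 8 (14Z)-2-methylidene-18-phenyloctadec-14-en-1-ol, via [(12Z)-16-phenylhexadec-12-en-1-yl]magnesium bromide 7 (not isolated)
Conditions: 5, Mg, THF, 45 °C; 6 premetalated with EtMgBr (1.0 equiv), CuI (10 mol %), THF/Et2O, −10 °C → rt; then aq NH4Cl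
Reagents that add atoms: none
Why: CuI-catalysed carbomagnesiation of a propargylic alkoxide; the alkoxide directs the alkyl group to the internal alkyne carbon, and protonolysis on work-up should release the 2-substituted allyl alcohol. Premetalation with the cheap Grignard reagent spares 7.

**Step 4**
Reactants: 8 (14Z)-2-methylidene-18-phenyloctadec-14-en-1-ol
Product: 9 {(2S)-2-[(12Z)-16-phenylhexadec-12-en-1-yl]oxiran-2-yl}methanol
Conditions: Ti(OiPr)4 (10 mol %), L-(+)-DIPT (12 mol %), tBuOOH (2 equiv), 4 Å MS, CH2Cl2, −20 °C
Reagents that add atoms: tert-butyl hydroperoxide, CC(C)(C)OO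
Why: Sharpless asymmetric epoxidation; only the allylic alkene is bound to titanium and epoxidised, so the chain alkene should not react. L-(+)-DIPT is the ligand that turns (E)-allylic alcohols into (2S,3S)-epoxy alcohols; the same face is attacked here, which sets C5 with the S descriptor. Sieves and low catalyst loading limit opening of the sensitive 2,2-disubstituted oxirane.

**Step 5**
Reactants: 9 {(2S)-2-[(12Z)-16-phenylhexadec-12-en-1-yl]oxiran-2-yl}methanol
Product: 10 {(2R)-2-[(12Z)-16-phenylhexadec-12-en-1-yl]oxiran-2-yl}methyl 4-methylbenzenesulfonate
Conditions: TsCl, Et3N, DMAP (cat.), CH2Cl2, 0 °C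
Reagents that add atoms: 4-methylbenzenesulfonyl chloride, Cc1ccc(cc1)S(Cl)(=O)=O
Why: Sulfonylation of a primary alcohol; no bond at C5 is touched, and the descriptor changes from S to R only because the sulfonate arm now outranks the oxirane CH2.

**Step 6**
Reactants: 10 {(2R)-2-[(12Z)-16-phenylhexadec-12-en-1-yl]oxiran-2-yl}methyl 4-methylbenzenesulfonate; 11 2-methyl-1,3-dithiane
Product: 14 (2R)-2-[(2-methyl-1,3-dithian-2-yl)methyl]-2-[(12Z)-16-phenylhexadec-12-en-1-yl]oxirane, via 2-lithio-2-methyl-1,3-dithiane 12 (not isolated), via ring-opened lithium alkoxide tosylate 13 (not isolated)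
Conditions: 11, nBuLi, THF, −30 °C; add to 10 (1.05 equiv of anion), THF, −78 → −20 °C; then rt
Reagents that add atoms: none
Why: Deprotonation of 11 gives the acyl anion equivalent 12, which opens the lithium-coordinated oxirane of 10 by SN2 attack at its CH2 and forms the C1–C6 bond (Corey–Seebach umpolung). The tertiary alkoxide 13 set free at C5 then displaces the neighbouring sulfonate on warming and closes the new oxirane in a 3-exo-tet mode. The closest known reaction type is the opening of epichlorohydrin or glycidyl sulfonates by lithiated dithianes with reclosure of the oxirane on the other arm. No stereocentre is formed; the C5–O bond is never broken, so the configuration from step 4 is carried over while the two methylene arms exchange roles. The step needs attack at the oxirane CH2 and not at the sulfonate CH2, because the two paths give the same constitution with mirror-image configuration. Release of ring strain and lithium activation of the oxirane oxygen favour the wanted path, and SN2 at the sulfonate carbon is retarded by the fully substituted neighbour; no dipolar additive is used for the addition, since it would mainly speed up the sulfonate displacement. One equivalent of anion and inverse addition at low temperature keep a second anion from opening the product oxirane, which forms only on warming.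

**Step 7**
Reactants: 14 (2R)-2-[(2-methyl-1,3-dithian-2-yl)methyl]-2-[(12Z)-16-phenylhexadec-12-en-1-yl]oxirane; 15 1,3-dithiane
Product: 17 (2S,14Z)-1-(1,3-dithian-2-yl)-2-[(2-methyl-1,3-dithian-2-yl)methyl]-18-phenyloctadec-14-en-2-ol, via 2-lithio-1,3-dithiane 16 (not isolated)
Conditions: 15, nBuLi, THF, −30 °C; then 14, THF/DMPU, −30 °C → rt; then H2O
Reagents that add atoms: none
Why: Second acyl-anion opening of a 2,2-disubstituted oxirane at its CH2 (SN2) forms C3–C4; the C5–O bond is again untouched, and the descriptor becomes S only through the change of substituent ranking.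

**Step 8**
Reactants: 17 (2S,14Z)-1-(1,3-dithian-2-yl)-2-[(2-methyl-1,3-dithian-2-yl)methyl]-18-phenyloctadec-14-en-2-ol
Product: 18 tert-butyl{[(2S,14Z)-1-(1,3-dithian-2-yl)-2-[(2-methyl-1,3-dithian-2-yl)methyl]-18-phenyloctadec-14-en-2-yl]oxy}dimethylsilane
Conditions: TBSOTf, 2,6-lutidine, CH2Cl2, 0 °C → rt
Reagents that add atoms: tert-butyldimethylsilyl trifluoromethanesulfonate, CC(C)(C)[Si](C)(C)OS(=O)(=O)C(F)(F)F
Why: Silyl triflate silylation of a hindered tertiary alcohol; the ether blocks retro-aldol cleavage once the carbonyls are unmasked, and its bulk is used later to bias the reduction.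

**Step 9**
Reactants: 18 tert-butyl{[(2S,14Z)-1-(1,3-dithian-2-yl)-2-[(2-methyl-1,3-dithian-2-yl)methyl]-18-phenyloctadec-14-en-2-yl]oxy}dimethylsilane
Product: 19 (3S)-3-[(tert-butyldimethylsilyl)oxy]-5-oxo-3-[(12Z)-16-phenylhexadec-12-en-1-yl]hexanal
Conditions: MeI, CaCO3, MeCN/H2O (4:1), 45 °C
Reagents that add atoms: water, O
Why: Alkylative dithioacetal hydrolysis (S-methylation, then hydrolysis of the sulfonium ion) under buffered, non-oxidising conditions; both carbonyls should be released without touching the chain alkene, the silyl ether or the base-sensitive β-silyloxy carbonyl array.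

**Step 10**
Reactants: 19 (3S)-3-[(tert-butyldimethylsilyl)oxy]-5-oxo-3-[(12Z)-16-phenylhexadec-12-en-1-yl]hexanal
Product: 21 (5S)-5-[(tert-butyldimethylsilyl)oxy]-5-[(12Z)-16-phenylhexadec-12-en-1-yl]cyclohex-2-en-1-one, via cyclic aldol adduct 20 (not isolated)
Conditions: piperidine (0.2 equiv), AcOH (0.2 equiv), PhMe, rt → 40 °C
Reagents that add atoms: none
Why: Amine-catalysed intramolecular aldol condensation; only the ketone methyl group can reach the aldehyde through a six-membered transition state (6-exo-trig), and loss of water from 20 gives the conjugated enone. The buffered amine salt is chosen to spare the β-silyloxy group.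

**Step 11**
Reactants: 21 (5S)-5-[(tert-butyldimethylsilyl)oxy]-5-[(12Z)-16-phenylhexadec-12-en-1-yl]cyclohex-2-en-1-one
Product: 22 (1S,5S)-5-[(tert-butyldimethylsilyl)oxy]-5-[(12Z)-16-phenylhexadec-12-en-1-yl]cyclohex-2-en-1-ol
Conditions: NaBH4, CeCl3·7H2O, MeOH, −78 °C
Reagents that add atoms: none
Why: Luche reduction, 1,2-selective for the enone. In the favoured half-chair the chain is pseudo-equatorial and the silyloxy group pseudo-axial, so the bulky axial C5–O substituent should shield its own face; hydride is expected from the opposite face, placing the new C1 hydroxyl cis to the C5 oxygen (C1 = S).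

**Step 12**
Reactants: 22 (1S,5S)-5-[(tert-butyldimethylsilyl)oxy]-5-[(12Z)-16-phenylhexadec-12-en-1-yl]cyclohex-2-en-1-ol
Product: 23 (1S,3S)-1-[(12Z)-16-phenylhexadec-12-en-1-yl]cyclohex-4-ene-1,3-diol
Conditions: TBAF, THF, rt → 45 °C
Reagents that add atoms: none
Why: Fluoride-induced desilylation driven by the Si–F bond; the conditions are basic and non-ionising, so the allylic and tertiary carbinols and the cis alkene should survive.

## Compound list

1 | 5-phenylpent-1-yne | C#CCCCc1ccccc1 | starting material
2 | 1,11-dibromoundecane | BrCCCCCCCCCCCBr | starting material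
3 | lithium 5-phenylpent-1-yn-1-ide | [Li]C#CCCCc1ccccc1 | intermediate
4 | (16-bromohexadec-4-yn-1-yl)benzene | BrCCCCCCCCCCCC#CCCCc1ccccc1 | intermediate
5 | [(4Z)-16-bromohexadec-4-en-1-yl]benzene | BrCCCCCCCCCCC/C=C\CCCc1ccccc1 | intermediate
6 | prop-2-yn-1-ol | C#CCO | starting material
7 | [(12Z)-16-phenylhexadec-12-en-1-yl]magnesium bromide | Br[Mg]CCCCCCCCCCC/C=C\CCCc1ccccc1 | intermediate
8 | (14Z)-2-methylidene-18-phenyloctadec-14-en-1-ol | C=C(CO)CCCCCCCCCCC/C=C\CCCc1ccccc1 | intermediate
9 | {(2S)-2-[(12Z)-16-phenylhexadec-12-en-1-yl]oxiran-2-yl}methanol | OC[C@@]1(CCCCCCCCCCC/C=C\CCCc2ccccc2)CO1 | intermediate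
10 | {(2R)-2-[(12Z)-16-phenylhexadec-12-en-1-yl]oxiran-2-yl}methyl 4-methylbenzenesulfonate | Cc1ccc(cc1)S(=O)(=O)OC[C@@]1(CCCCCCCCCCC/C=C\CCCc2ccccc2)CO1 | intermediate
11 | 2-methyl-1,3-dithiane | CC1SCCCS1 | starting material
12 | 2-lithio-2-methyl-1,3-dithiane | [Li]C1(C)SCCCS1 | intermediate
13 | lithium (2R,14Z)-1-(2-methyl-1,3-dithian-2-yl)-2-{[(4-methylbenzenesulfonyl)oxy]methyl}-18-phenyloctadec-14-en-2-olate | [Li]O[C@](CC1(C)SCCCS1)(COS(=O)(=O)c2ccc(C)cc2)CCCCCCCCCCC/C=C\CCCc3ccccc3 | intermediate
14 | (2R)-2-[(2-methyl-1,3-dithian-2-yl)methyl]-2-[(12Z)-16-phenylhexadec-12-en-1-yl]oxirane | CC1(SCCCS1)C[C@]2(CCCCCCCCCCC/C=C\CCCc3ccccc3)CO2 | intermediate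
15 | 1,3-dithiane | C1CSCSC1 | starting material
16 | 2-lithio-1,3-dithiane | [Li]C1SCCCS1 | intermediate
17 | (2S,14Z)-1-(1,3-dithian-2-yl)-2-[(2-methyl-1,3-dithian-2-yl)methyl]-18-phenyloctadec-14-en-2-ol | CC1(SCCCS1)C[C@@](O)(CC2SCCCS2)CCCCCCCCCCC/C=C\CCCc3ccccc3 | intermediate
18 | tert-butyl{[(2S,14Z)-1-(1,3-dithian-2-yl)-2-[(2-methyl-1,3-dithian-2-yl)methyl]-18-phenyloctadec-14-en-2-yl]oxy}dimethylsilane | CC1(SCCCS1)C[C@@](O[Si](C)(C)C(C)(C)C)(CC2SCCCS2)CCCCCCCCCCC/C=C\CCCc3ccccc3 | intermediate
19 | (3S)-3-[(tert-butyldimethylsilyl)oxy]-5-oxo-3-[(12Z)-16-phenylhexadec-12-en-1-yl]hexanal | CC(=O)C[C@@](O[Si](C)(C)C(C)(C)C)(CC=O)CCCCCCCCCCC/C=C\CCCc1ccccc1 | intermediate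
20 | (3S)-3-[(tert-butyldimethylsilyl)oxy]-5-hydroxy-3-[(12Z)-16-phenylhexadec-12-en-1-yl]cyclohexan-1-one (both C5 epimers) | O=C1CC(O)C[C@@](O[Si](C)(C)C(C)(C)C)(CCCCCCCCCCC/C=C\CCCc2ccccc2)C1 | intermediate
21 | (5S)-5-[(tert-butyldimethylsilyl)oxy]-5-[(12Z)-16-phenylhexadec-12-en-1-yl]cyclohex-2-en-1-one | O=C1C=CC[C@@](O[Si](C)(C)C(C)(C)C)(CCCCCCCCCCC/C=C\CCCc2ccccc2)C1 | intermediate
22 | (1S,5S)-5-[(tert-butyldimethylsilyl)oxy]-5-[(12Z)-16-phenylhexadec-12-en-1-yl]cyclohex-2-en-1-ol | O[C@@H]1C=CC[C@@](O[Si](C)(C)C(C)(C)C)(CCCCCCCCCCC/C=C\CCCc2ccccc2)C1 | intermediate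
23 | (1S,3S)-1-[(12Z)-16-phenylhexadec-12-en-1-yl]cyclohex-4-ene-1,3-diol | O[C@@H]1C=CC[C@@](O)(CCCCCCCCCCC/C=C\CCCc2ccccc2)C1 | target

## Step count and least certain steps

Total step count: 12. Longest linear sequence: 12 steps (1 or 2 to 23).

**Step 6 (key step).**
- What may go wrong: part of the anion may displace the sulfonate directly instead of opening the oxirane. Both paths give the same constitution but mirror-image configuration, so the enantiomeric purity would be eroded. A second anion may also add to the product oxirane if closure is fast at the addition temperature.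
- Fallback, separating C–C bond formation from oxirane closure: epoxy alcohol 9 is treated with two equivalents of 12 (the first deprotonates the hydroxyl), so that the oxirane CH2 is the only electrophilic carbon. This should give (2R)-3-(2-methyl-1,3-dithian-2-yl)-2-[(12Z)-16-phenylhexadec-12-en-1-yl]propane-1,2-diol F1. Selective sulfonylation of its primary hydroxyl (TsCl, Et3N, catalytic Bu2SnO) gives (2R,14Z)-2-hydroxy-2-[(2-methyl-1,3-dithian-2-yl)methyl]-18-phenyloctadec-14-en-1-yl 4-methylbenzenesulfonate F2. K2CO3 in MeOH then closes the oxirane and returns to 14.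

**Step 10.**
- What may go wrong: β-elimination of the silyloxy group, either from the aldehyde enamine before ring closure or by enolisation of the product toward C6, which ends in aromatisation.
- Fallback, splitting addition and dehydration: keto aldehyde 19 is deprotonated kinetically at the methyl group with LiN(SiMe3)2 in THF at −78 °C, so that the lithium enolate closes onto the aldehyde and the cyclic aldol 20 is isolated after a cold quench. Treatment of 20 with MsCl and Et3N at 0 °C gives (3S)-3-[(tert-butyldimethylsilyl)oxy]-5-[(methanesulfonyl)oxy]-3-[(12Z)-16-phenylhexadec-12-en-1-yl]cyclohexan-1-one F3. F3 loses methanesulfonate in the same flask, because the sulfonate is by far the better leaving group, and the route is rejoined at 21.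

**Step 11.**
- What may go wrong: poor facial selectivity. Both half-chair conformers of 21 carry an axial substituent on C5, and hydride delivery on the face of the silyloxy group would give the C1 epimer.
- Fallback, correcting C1 by inversion instead of by facial control: the epimer obtained from 21, (1R,5S)-5-[(tert-butyldimethylsilyl)oxy]-5-[(12Z)-16-phenylhexadec-12-en-1-yl]cyclohex-2-en-1-ol F4, is subjected to a Mitsunobu reaction (4-nitrobenzoic acid, PPh3, DIAD, THF, 0 °C). This should give, with inversion, (1S,5S)-5-[(tert-butyldimethylsilyl)oxy]-5-[(12Z)-16-phenylhexadec-12-en-1-yl]cyclohex-2-en-1-yl 4-nitrobenzoate F5. Methanolysis with K2CO3 in MeOH returns to 22.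

**Step 3.**
- What may go wrong: incomplete carbometalation, through protonolysis of 7 by the substrate or slow addition to the alkoxide, and copper-mediated homocoupling of the chain.
- Fallback, building the allyl alcohol from a malonate instead of an alkyne: bromide 5 alkylates the sodium enolate of diethyl malonate (NaH, THF/DMF) to give diethyl 2-[(12Z)-16-phenylhexadec-12-en-1-yl]propanedioate F6. Reduction of the sodium enolate of F6 with LiAlH4 in refluxing DME (the malonate-enolate reduction to 2-substituted allyl alcohols) returns to 8.

## Further compounds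

F1 | step 6 | (2R)-3-(2-methyl-1,3-dithian-2-yl)-2-[(12Z)-16-phenylhexadec-12-en-1-yl]propane-1,2-diol | OC[C@](O)(CC1(C)SCCCS1)CCCCCCCCCCC/C=C\CCCc2ccccc2
F2 | step 6 | (2R,14Z)-2-hydroxy-2-[(2-methyl-1,3-dithian-2-yl)methyl]-18-phenyloctadec-14-en-1-yl 4-methylbenzenesulfonate | Cc1ccc(cc1)S(=O)(=O)OC[C@](O)(CC2(C)SCCCS2)CCCCCCCCCCC/C=C\CCCc3ccccc3
F3 | step 10 | (3S)-3-[(tert-butyldimethylsilyl)oxy]-5-[(methanesulfonyl)oxy]-3-[(12Z)-16-phenylhexadec-12-en-1-yl]cyclohexan-1-one (both C5 epimers) | O=C1CC(OS(C)(=O)=O)C[C@@](O[Si](C)(C)C(C)(C)C)(CCCCCCCCCCC/C=C\CCCc2ccccc2)C1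
F4 | step 11 | (1R,5S)-5-[(tert-butyldimethylsilyl)oxy]-5-[(12Z)-16-phenylhexadec-12-en-1-yl]cyclohex-2-en-1-ol | O[C@H]1C=CC[C@@](O[Si](C)(C)C(C)(C)C)(CCCCCCCCCCC/C=C\CCCc2ccccc2)C1
F5 | step 11 | (1S,5S)-5-[(tert-butyldimethylsilyl)oxy]-5-[(12Z)-16-phenylhexadec-12-en-1-yl]cyclohex-2-en-1-yl 4-nitrobenzoate | O=C(O[C@@H]1C=CC[C@@](O[Si](C)(C)C(C)(C)C)(CCCCCCCCCCC/C=C\CCCc2ccccc2)C1)c3ccc(cc3)[N+](=O)[O-]
F6 | step 3 | diethyl 2-[(12Z)-16-phenylhexadec-12-en-1-yl]propanedioate | CCOC(=O)C(CCCCCCCCCCC/C=C\CCCc1ccccc1)C(=O)OCC
A1 | alternative 1 | 8-iodo-5-(16-phenylhexadec-12-yn-1-yl)-2,4-dioxabicyclo[3.3.1]nonan-3-one (bridged iodocarbonate, iodine on C8 trans to the carbonate oxygen on C1) | O=C1O[C@@H]2[C@@H](I)CC[C@](CCCCCCCCCCCC#CCCCc3ccccc3)(O1)C2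
A2 | alternative 1 | tert-butyl (1S)-1-(16-phenylhexadec-12-yn-1-yl)cyclohex-3-en-1-yl carbonate | CC(C)(C)OC(=O)O[C@@]1(CCCCCCCCCCCC#CCCCc2ccccc2)CCC=CC1
A3 | alternative 1 | cyclohex-3-en-1-one | O=C1CC=CCC1
A4 | alternative 2 | cis-1,5-bis[(tert-butyldimethylsilyl)oxy]cyclohex-3-ene-1-carboxylic acid (both carbinol carbons configured as in the target) | CC(C)(C)[Si](C)(C)O[C@@H]1C=CC[C@@](O[Si](C)(C)C(C)(C)C)(C(=O)O)C1
A5 | alternative 2 | (5S,6S)-3,5-bis[(tert-butyldimethylsilyl)oxy]-6-ethenyloxan-2-one (either C3 epimer) | C=C[C@@H]1OC(=O)C(O[Si](C)(C)C(C)(C)C)C[C@@H]1O[Si](C)(C)C(C)(C)C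
A6 | alternative 2 | (2S,3S)-3,5,6-tris[(tert-butyldimethylsilyl)oxy]-2-ethenyl-3,4-dihydro-2H-pyran | C=C[C@@H]1OC(O[Si](C)(C)C(C)(C)C)=C(O[Si](C)(C)C(C)(C)C)C[C@@H]1O[Si](C)(C)C(C)(C)C
A7 | alternative 3 | (5S)-5-[(tert-butyldimethylsilyl)oxy]-5-[(12Z)-16-phenylhexadec-12-en-1-yl]cyclohex-2-en-1-one (identical with 21) | O=C1C=CC[C@@](O[Si](C)(C)C(C)(C)C)(CCCCCCCCCCC/C=C\CCCc2ccccc2)C1
A8 | alternative 3 | 3-[(tert-butyldimethylsilyl)oxy]-3-[(12Z)-16-phenylhexadec-12-en-1-yl]cyclobutan-1-one | O=C1CC(O[Si](C)(C)C(C)(C)C)(CCCCCCCCCCC/C=C\CCCc2ccccc2)C1
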